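We must decide which recipe goes forward, so we want one number that says how much starting material ends as target.

| flask | starting material | reagent | protic impurity | initiator | remark | time |
|---|---|---|---|---|---|---|
| dawn | 20 mM | 1.2 equiv (fed, over 4.0 min) | 0.13 mM | 4 mol% | run made earlier |  |
| midnight | 20 mM | 1.2 equiv (fed, over 4.0 min) | 0.26 mM | 4 mol% | run made earlier |  |
| alpha | 20 mM | 1.80 equiv (fed, over 1.2 min) | 0.400 mM | 2.5 mol% |  | 50 min |
| zeta | 20 mM | 1.20 equiv (fed, over 4.0 min) | 0.400 mM | 2.5 mol% |  | 50 min |
| theta | 20 mM | 3.60 equiv (fed, over 6.0 min) | 0.250 mM | 4 mol% |  | 50 min |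
| eta | 20 mM | 1.20 equiv (fed, over 4.0 min) | 0.400 mM | 4 mol% |  | 50 min |

| run | time / min | target / % | starting material / % |
|---|---|---|---|
| dawn | 5.00 | 33.8 | 54.0 |
| dawn | 10.0 | 60.1 | 6.0 |
| dawn | 15.0 | 64.7 | 1.1 |
| dawn | 20.0 | 63.4 | 0 |
| dawn | 25.0 | 63.9 | 0.9 |
| dawn | 30.0 | 63.7 | 1.1 |
| dawn | 40.0 | 64.8 | 0.1 |
| midnight | 5.00 | 30.6 | 52.4 |
| midnight | 10.0 | 61.1 | 6.3 |
| midnight | 15.0 | 64.6 | 1.4 |
| midnight | 20.0 | 64.7 | 0 |
| midnight | 25.0 | 64.0 | 0 |
| midnight | 30.0 | 64.6 | 0.7 |
| midnight | 40.0 | 64.1 | 0.5 |

(readings scatter by 1 percentage point)

1. ranking by amount of target, in percent of the starting material charged, from high to low, at 50 min (alpha / zeta / theta / eta)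
2. the amount of target, in percent of the starting material charged of the flask you put first, at 50 min
3. the amount of target, in percent of the starting material charged of the flask you put last, at 50 min

- no earlier run changes the charge of initiator; that part of a forecast is a guess

Two readings seem not to fit. Pooling dawn and midnight, 68.8% of the starting material used up to 5.00 min became target, but 60.4% of that used between 5.00 min and 10.0 min. So the yield falls as target builds. Yet after 15.0 min target stands flat, at 63.9% by 25.0 min.

Both fit if the loss takes one target and one starting material together; that is our supposition. The loss then stops with the starting material, and midnight reads 0% left at 25.0 min. Each target lost has cost one more starting material, so we count the charge used: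

made = (100% + target) / 2 = 82.0%

lost = (100% − target) / 2 = 18.0%

split = made / lost = 4.55

This split, starting material through the making step per starting material through the loss, is a whole-run selectivity factor. Target comes back from it as (split − 1) / (split + 1).

Dawn and midnight, at 0.13 mM and 0.26 mM of impurity, read 63.9% and 64.0%, so we keep eta at 63.9%. For initiator we guess that the making speed, and so the split, goes with its square root:

zeta: split = 3.60, target = 56.5%

No run moves reagent. We expect more of it to raise the split, so we put theta first and zeta last, and leave alpha against eta open.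

The forecast gives theta > eta > alpha > zeta, with 66% first and 48% last, holding that “Impurity 0.40 mM nearly cancels 0.5 mM initiator”. The flasks give theta > alpha > eta > zeta, from 75.0% down to 60.3%.

    initiator → 2 initiating radical (k = 0.00150 min⁻¹)
    starting material + initiating radical → chain carrier (k = 2.90 × 10⁶ L mol⁻¹ s⁻¹)
    reagent + chain carrier → target + initiating radical (k = 2.30 × 10⁵ L mol⁻¹ s⁻¹)
    2 initiating radical → ended chains A (k = 1.00 × 10⁹ L mol⁻¹ s⁻¹)
    2 chain carrier → ended chains B (k = 2.00 × 10⁸ L mol⁻¹ s⁻¹)
    starting material + protic impurity → quenched substrate (k = 64.0 L mol⁻¹ min⁻¹)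
    starting material + target → side product (k = 8.10 L mol⁻¹ min⁻¹)

Zeta's 60.3% is, by the same count, a split of 4.04, above our 3.60. At 5.83 min in zeta, the step into the chain uses starting material 3.3 times as fast as the path to side product, while that path gives target a half-life of 8.5 min, shorter than the 50 min of the run. Zeta's neighbour with 1 mol% of initiator ends at 51.5%, a split of 3.12.

All runs are simulated from invented constants, noise included.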